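The data are simulated with made-up constants.

Percent of the Q charged is the unit that lets Monday's run and Friday's lie side by side, although their charges differ; the flask asked about is Monday's own, carried on to 12 h.

| flask | Q | Z | remark | time |
|---|---|---|---|---|
| Monday's | 0.33 M | 3.3 mM | the very flask that is asked about, followed so far |  |
| Friday's | 0.22 M | 3.3 mM | run made earlier |  |
| flask | 0.33 M | 3.3 mM |  | 12 h |

| run | time / h | Q / % | X / % | E / % |
|---|---|---|---|---|
| Monday's | 0.500 | 57.4 | 37.4 | 5.3 |
| Monday's | 0.833 | 52.3 | 41.2 | 6.0 |
| Monday's | 1.50 | 49.9 | 42.9 | 6.1 |
| Monday's | 3.00 | 50.3 | 43.0 | 7.3 |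
| Monday's | 6.00 | 49.8 | 42.8 | 6.6 |
| Friday's | 0.417 | 58.0 | 36.3 | 5.6 |
| Friday's | 0.667 | 53.5 | 40.5 | 6.1 |
| Friday's | 1.33 | 50.2 | 42.6 | 6.0 |
| Friday's | 2.50 | 49.9 | 43.0 | 6.3 |
| Friday's | 5.00 | 50.5 | 42.6 | 6.8 |

(readings scatter by 0.3 percentage points)

- the reaction counts as stopped when no species that holds the Q changes by six tenths of a point or more over the second half of the time

- why nothing more happens at 12 h, or that something still does (it is still moving / no working catalyst is left / forward and back rates have come level / all of Q has reacted)
- how much of the Q has reacted by 12 h
- how much X there is at 12 h, in percent of the Q charged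
- how much E there is at 12 h, in percent of the Q charged

The first question is what the end state must be. X over Q, taken once the readings lie flat, can be read twice and independently, from the last two readings of each run:

Monday: c_X/c_Q = 0.857

Friday: c_X/c_Q = 0.853

The two part by 0.00400 across unequal charges of Q, and Friday's run is the quicker, with Q at 58.0% by 0.417 h against 57.4% by 0.500 h on Monday. Unequal pace and one common quotient read as a balance of forward and back rates rather than a failing Z. Their mean, 0.855, is the end quotient, the ratio of X to Q at rest, an apparent equilibrium constant.

The same four readings give E over X as 0.158. If Q, X and E make up the whole charge, the share of Q at rest is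

1/(1 + end quotient + end quotient × E over X) = 50.3%

So this reckoning gives conversion 49.7%, X 43.0% and E 6.80%.

The second question is how fast that end is approached. On Monday the excess of Q over this level falls from 7.1 percentage points to 2 points between the first two readings, which reads as a half-life of 0.184 h. That is far shorter than 12 h, which holds 65.2 such half-lives.

The forecast says forward and back rates have come level, with conversion 50%, X 43% and E 6.6%, since “A common plateau despite different rates points to equilibrium”; it stands 0.26 points above this reckoning on conversion and 0.17 points below it on E.

    X + Z ⇌ E + Z, rate k1*[Z]*[X] forward; the back reaction follows from the equilibrium constant (K = 0.155, k = 0.226 M⁻¹ s⁻¹)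
    Q + Z ⇌ L (K = 5.00 M⁻¹, k = 0.248 M⁻¹ s⁻¹)
    L ⇌ Z + X (K = 0.172 M, k = 6.39 s⁻¹)

The flask's answer is that forward and back rates have come level, with conversion 50.1%, X 42.9% and E 6.66%. L, a form of the catalyst that the balance above did not count, stands at 45.2% of the Z charged at 12.0 h, which is 0.452% of the Q charged in this flask. The end quotient times this flask's free Q, 50%, gives X 42.8%. For the neighbour flask with 0.13 M of Q, where free Q stands at 50%, it gives 42.8%, and that flask holds 42.9%. The slowest mode of this flask has a half-life of 0.223 h at 12.0 h, short beside 12 h. Ten times the time leaves conversion at 50.1%, X at 42.9% and E at 6.66%, a shift in E less than the scatter of 0.3 points.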